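A direct plan would add a prenylzinc reagent to furan-3-carbaldehyde A1 to give racemic carbinol A2, turn A2 into the (S)-senecioate A3 by an acylative dynamic kinetic resolution, and join the arene last by C–H borylation of the furan and Suzuki coupling with bromohydroquinone A4.
Its weakest step would be the resolution: the only stereocentre, made racemic one step before, would rest on an untried pairing of an acyl-transfer catalyst, a ruthenium racemisation catalyst and an unsaturated acyl donor.
The closing borylation–arylation would be least welcome on late material: it would have to tell C5 from C2 of the furan and would expose the ester and a free, air-sensitive hydroquinone to palladium and aqueous base.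
The hot, linear-selective prenylation would buy no stereochemistry at all.

**Plan of the new route** (furan numbering: O1, C2 aryl, C3–H, C4 side chain, C5–H)
The retrosynthesis cuts, in one step, the furan O1–C2 bond and the C–O bond between the carbinol carbon and the ester oxygen, which leaves an acyclic 2-alkynyl enal and free senecioic acid.
A second cut at the alkyne–alkene bond (later C3–C4) gives an aryl alkyne and an α-iodo enal.
The benzene ring is bought and the furan ring arises last, in the key step.
This is possible because the carbinol carbon sits on C4, next to the unsubstituted C5–H and 1,3 to the aryl-bearing C2: O1/C5 are the formyl group of an enal, C4 its α-carbon, the carbinol carbon its β-carbon, and the acid of the natural ester is the nucleophile the cyclisation needs.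
No racemate is made and mended, no finished furan is functionalised or coupled, and no forcing prenylation is needed.

Key step: step 7

Assumption: the sense of induction of the chiral phosphate in step 7 cannot be predicted with certainty; the (R)-phosphate is written on the working assumption that it delivers the (S)-ester, and its mirror image would be used if a trial showed the opposite sense.

Step 1
Reactants: 1 prop-2-yn-1-ol; 2 1-bromo-3-methylbut-2-ene (prenyl bromide)
Product: 3 6-methylhept-5-en-2-yn-1-ol
Conditions: CuI (10 mol %), K2CO3 (1.5 equiv), n-Bu4NBr (10 mol %), DMF, rt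
Reagents that add atoms: none
Why: Copper-catalysed allyl–alkyne coupling: the copper acetylide formed from 1 and carbonate displaces bromide at the unhindered CH2 terminus of the prenyl group (SN2, not SN2'), which should give the skipped enyne with the linear prenyl chain while the free hydroxyl is left alone.

Step 2
Reactants: 3 6-methylhept-5-en-2-yn-1-ol
Product: 4 (E)-6-methylhepta-2,5-dienal
Conditions: (η5-C9H7)Ru(PPh3)2Cl (3 mol %), In(OTf)3 (3 mol %), camphorsulfonic acid (5 mol %), THF, reflux
Reagents that add atoms: none
Why: Ruthenium-catalysed redox isomerisation of a primary propargylic alcohol: the hydrogen taken from the carbinol carbon is returned to the alkyne and protonation of the vinylruthenium species should give the (E)-enal in one redox-neutral step, the isolated trisubstituted alkene being a spectator.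

Step 3
Reactants: 4 (E)-6-methylhepta-2,5-dienal
Product: 5 (Z)-2-iodo-6-methylhepta-2,5-dienal
Conditions: I2 (1.5 equiv), DMAP (20 mol %), K2CO3 (1.2 equiv), THF–H2O 1:1, 0 °C → rt, dark
Reagents that add atoms: iodine, II
Why: Amine-catalysed α-iodination of an enal (conjugate addition of DMAP, iodination of the resulting enolate, elimination of DMAP), which should give the more stable (Z)-α-iodoenal with the formyl group still trans to the chain.

Step 4
Reactants: 6 2,5-dihydroxybenzaldehyde
Product: 7 2,5-bis(tert-butyldimethylsilyloxy)benzaldehyde
Conditions: TBSCl (2.4 equiv), imidazole (5 equiv), DMF, rt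
Reagents that add atoms: tert-butyldimethylsilyl chloride, CC(C)(C)[Si](C)(C)Cl
Why: Imidazole-promoted silylation of both phenols; the silyl ethers mask the oxidation-prone hydroquinone, keep the ortho oxygen from adding to the alkyne in later steps, and can be removed with fluoride without harm to an ester.

Step 5
Reactants: 7 2,5-bis(tert-butyldimethylsilyloxy)benzaldehyde
Product: 8 1,4-bis(tert-butyldimethylsilyloxy)-2-ethynylbenzene
Conditions: Me3SiCHN2 (1.2 equiv), LiN(i-Pr)2 (1.2 equiv), THF, −78 °C; then 7, −78 → 0 °C
Reagents that add atoms: (trimethylsilyl)diazomethane, C[Si](C)(C)C=[N+]=[N-]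
Why: Colvin rearrangement: lithiated (trimethylsilyl)diazomethane adds to the aldehyde, Peterson-type loss of lithium trimethylsilanolate gives a diazoalkene, and loss of N2 with 1,2-hydrogen shift in the alkylidene carbene should give the terminal alkyne under aprotic conditions that spare the aryl silyl ethers.

Step 6
Reactants: 5 (Z)-2-iodo-6-methylhepta-2,5-dienal; 8 1,4-bis(tert-butyldimethylsilyloxy)-2-ethynylbenzene
Product: 9 (E)-2-{[2,5-bis(tert-butyldimethylsilyloxy)phenyl]ethynyl}-6-methylhepta-2,5-dienal
Conditions: Pd(PPh3)2Cl2 (3 mol %), CuI (5 mol %), i-Pr2NH (2 equiv), THF, 0 °C, dark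
Reagents that add atoms: none
Why: Sonogashira coupling: the C–I bond of the α-iodoenal adds to zerovalent palladium fast enough for coupling with the copper acetylide of 8 at 0 °C with retention of alkene geometry, so that the base-sensitive skipped dienal is exposed to amine only briefly.

Step 7
Reactants: 9 (E)-2-{[2,5-bis(tert-butyldimethylsilyloxy)phenyl]ethynyl}-6-methylhepta-2,5-dienal; 10 3-methylbut-2-enoic acid (senecioic acid)
Product: 12 (S)-1-{5-[2,5-bis(tert-butyldimethylsilyloxy)phenyl]furan-3-yl}-4-methylpent-3-en-1-yl 3-methylbut-2-enoate, via aurated alkylidenefuranylium ion 11 (not isolated)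
Conditions: Ph3PAuCl (5 mol %), Ag[(R)-TRIP] (5 mol %; silver salt of (R)-3,3'-bis(2,4,6-triisopropylphenyl)-1,1'-binaphthyl-2,2'-diyl hydrogen phosphate), 10 (3 equiv), 4 Å molecular sieves, toluene, −20 °C
Reagents that add atoms: none
Why: Proposed new method: monovalent gold activates the alkyne of 9, the aldehyde oxygen closes the furan by 5-endo-dig attack on the aryl-bearing alkyne carbon (new O1–C2 bond) to give the C3-aurated furylium ion 11 with an exocyclic alkylidene on C4, and the carboxylic acid 10 then adds to the exocyclic carbon (the former enal β-carbon; new C–O bond of the ester) before protodeauration at C3 returns the catalyst. The closest known reaction type is the gold- or copper-catalysed cycloisomerisation of 2-(1-alkynyl)-2-alken-1-ones with added nucleophiles (alcohols, water, indoles), which gives furans carrying the nucleophile on the side-chain carbon and is known in enantioselective form for indoles with a chiral copper phosphate, together with chiral-phosphate-counterion gold catalysis of carboxylic acid additions to allenes; new here are the enantioselective intermolecular capture by a carboxylic acid and the use of an enal in place of an enone. The only new stereocentre is controlled by the chiral phosphate: in toluene it is ion-paired with cation 11 and hydrogen-bonded through P=O to the O–H of 10, so that the acid is delivered to one face of the planar exocyclic carbon, while the Ph3PAu group on the neighbouring C3 further differentiates the faces; a carboxylic acid is too weak an acid to displace the phosphate from the ion pair. The step needs (a) attack at the exocyclic carbon and not at C5, secured because only that mode gives the aromatic furan (an adduct at C5 would be an allylic acylal that can revert or shift its acyloxy group 1,3 to the same product), (b) ring closure by the aldehyde oxygen and not by the ortho silyloxy oxygen, secured by the bulky silyl group and the greater nucleophilicity of the conjugated carbonyl, and (c) capture of 11 by the acid faster than proton loss from the doubly allylic CH2 to a diene, for which the excess of 10, the low temperature and the non-polar medium are chosen.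

Step 8
Reactants: 12 (S)-1-{5-[2,5-bis(tert-butyldimethylsilyloxy)phenyl]furan-3-yl}-4-methylpent-3-en-1-yl 3-methylbut-2-enoate
Product: 13 (S)-1-[5-(2,5-dihydroxyphenyl)furan-3-yl]-4-methylpent-3-en-1-yl 3-methylbut-2-enoate
Conditions: n-Bu4NF (2.2 equiv), AcOH (2.5 equiv), THF, 0 °C, argon; work-up with degassed pH 6 phosphate buffer
Reagents that add atoms: none
Why: Fluoride cleavage of aryl silyl ethers, which are far more labile than the alkyl ester; the acetic acid buffer keeps phenolate concentration low, so that the senecioate, the ionisable furan-3-ylmethyl C–O bond and hence the stereocentre should stay untouched and the hydroquinone is protected from oxidation under argon.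

**Compound list**
1 | prop-2-yn-1-ol | C#CCO | starting material
2 | 1-bromo-3-methylbut-2-ene (prenyl bromide) | CC(C)=CCBr | starting material
3 | 6-methylhept-5-en-2-yn-1-ol | CC(C)=CCC#CCO | intermediate
4 | (E)-6-methylhepta-2,5-dienal | O=C/C=C/CC=C(C)C | intermediate
5 | (Z)-2-iodo-6-methylhepta-2,5-dienal | O=C/C(I)=C/CC=C(C)C | intermediate
6 | 2,5-dihydroxybenzaldehyde | O=Cc1cc(O)ccc1O | starting material
7 | 2,5-bis(tert-butyldimethylsilyloxy)benzaldehyde | O=Cc1cc(O[Si](C)(C)C(C)(C)C)ccc1O[Si](C)(C)C(C)(C)C | intermediate
8 | 1,4-bis(tert-butyldimethylsilyloxy)-2-ethynylbenzene | C#Cc1cc(O[Si](C)(C)C(C)(C)C)ccc1O[Si](C)(C)C(C)(C)C | intermediate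
9 | (E)-2-{[2,5-bis(tert-butyldimethylsilyloxy)phenyl]ethynyl}-6-methylhepta-2,5-dienal | O=C/C(C#Cc1cc(O[Si](C)(C)C(C)(C)C)ccc1O[Si](C)(C)C(C)(C)C)=C/CC=C(C)C | intermediate
10 | 3-methylbut-2-enoic acid (senecioic acid) | CC(C)=CC(=O)O | starting material
11 | {2-[2,5-bis(tert-butyldimethylsilyloxy)phenyl]-4-(4-methylpent-3-en-1-ylidene)-4H-furan-1-ium-3-yl}(triphenylphosphine)gold cation, paired with the chiral phosphate (not isolated) | CC(C)=CCC=C1C=[O+]C(c2cc(O[Si](C)(C)C(C)(C)C)ccc2O[Si](C)(C)C(C)(C)C)=C1[Au-][P+](c1ccccc1)(c1ccccc1)c1ccccc1 | intermediate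
12 | (S)-1-{5-[2,5-bis(tert-butyldimethylsilyloxy)phenyl]furan-3-yl}-4-methylpent-3-en-1-yl 3-methylbut-2-enoate | CC(C)=CC[C@H](OC(=O)C=C(C)C)c1coc(-c2cc(O[Si](C)(C)C(C)(C)C)ccc2O[Si](C)(C)C(C)(C)C)c1 | intermediate
13 | (S)-1-[5-(2,5-dihydroxyphenyl)furan-3-yl]-4-methylpent-3-en-1-yl 3-methylbut-2-enoate | CC(C)=CC[C@H](OC(=O)C=C(C)C)c1coc(-c2cc(O)ccc2O)c1 | target

**Step count**
Total: 8 steps. Longest linear sequence: 6 steps (steps 1, 2, 3, 6, 7, 8).

**Steps most likely to fail**

Step 7 (Proposed new method). What may go wrong is poor facial selectivity in the capture of cation 11 by the acid, or proton loss from the doubly allylic CH2 of 11 outrunning capture. The fallback uses known chemistry, sets out from 9 and comes back at 12. The same cycloisomerisation would be run with an achiral catalyst (Ph3PAuCl/AgOTf, 2 mol %) in wet THF, so that water is the nucleophile, to give racemic 1-{5-[2,5-bis(tert-butyldimethylsilyloxy)phenyl]furan-3-yl}-4-methylpent-3-en-1-ol F1. Dess–Martin oxidation (NaHCO3, CH2Cl2) would give 1-{5-[2,5-bis(tert-butyldimethylsilyloxy)phenyl]furan-3-yl}-4-methylpent-3-en-1-one F2. Corey–Bakshi–Shibata reduction with the (R)-2-methyl-oxazaborolidine and catecholborane (toluene, −78 °C; the arylfuranyl group as the large substituent) should give (S)-1-{5-[2,5-bis(tert-butyldimethylsilyloxy)phenyl]furan-3-yl}-4-methylpent-3-en-1-ol F3. Steglich esterification with 10 (DCC, DMAP, CH2Cl2, 0 °C) would return to 12.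

Step 3. What may go wrong is attack of iodine or hypoiodite on the trisubstituted alkene, or base-induced migration of the skipped double bond into conjugation during iodination; the same vinylogous acidity also threatens step 6. The fallback sets out from 3 and comes back at 9, so it bypasses steps 2, 3 and 6. Ruthenium-catalysed trans-hydrostannation of the propargylic alcohol ([(η5-C5Me5)RuCl]4, Bu3SnH, CH2Cl2, rt) would place tin on the carbon next to the carbinol and give (Z)-6-methyl-2-(tributylstannyl)hepta-2,5-dien-1-ol F4. Iododestannylation (I2, CH2Cl2, 0 °C) would give (Z)-2-iodo-6-methylhepta-2,5-dien-1-ol F5. Sonogashira coupling with 8 at the alcohol oxidation level, where no enolisable carbonyl is present (Pd(PPh3)2Cl2, CuI, i-Pr2NH, THF), would give (E)-2-{[2,5-bis(tert-butyldimethylsilyloxy)phenyl]ethynyl}-6-methylhepta-2,5-dien-1-ol F6. Oxidation of the allylic alcohol with MnO2 (CH2Cl2, rt) would give 9.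

Step 8. What may go wrong is air oxidation of the liberated hydroquinone to the quinone, or slow ester loss under fluoride, during desilylation and chromatography. The fallback sets out from 12 and comes back at 13. Desilylation would be followed by deliberate oxidation of the crude phenol mixture with Ag2O (CH2Cl2) to the quinone (S)-1-[5-(3,6-dioxocyclohexa-1,4-dien-1-yl)furan-3-yl]-4-methylpent-3-en-1-yl 3-methylbut-2-enoate F7. F7 would be purified and then reduced with aqueous Na2S2O4 (EtOAc–H2O, argon) to 13 immediately before use.

**Further compounds**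
F1 | step 7 | (±)-1-{5-[2,5-bis(tert-butyldimethylsilyloxy)phenyl]furan-3-yl}-4-methylpent-3-en-1-ol | CC(C)=CCC(O)c1coc(-c2cc(O[Si](C)(C)C(C)(C)C)ccc2O[Si](C)(C)C(C)(C)C)c1
F2 | step 7 | 1-{5-[2,5-bis(tert-butyldimethylsilyloxy)phenyl]furan-3-yl}-4-methylpent-3-en-1-one | CC(C)=CCC(=O)c1coc(-c2cc(O[Si](C)(C)C(C)(C)C)ccc2O[Si](C)(C)C(C)(C)C)c1
F3 | step 7 | (S)-1-{5-[2,5-bis(tert-butyldimethylsilyloxy)phenyl]furan-3-yl}-4-methylpent-3-en-1-ol | CC(C)=CC[C@H](O)c1coc(-c2cc(O[Si](C)(C)C(C)(C)C)ccc2O[Si](C)(C)C(C)(C)C)c1
F4 | step 3 | (Z)-6-methyl-2-(tributylstannyl)hepta-2,5-dien-1-ol | OC/C([Sn](CCCC)(CCCC)CCCC)=C/CC=C(C)C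
F5 | step 3 | (Z)-2-iodo-6-methylhepta-2,5-dien-1-ol | OC/C(I)=C/CC=C(C)C
F6 | step 3 | (E)-2-{[2,5-bis(tert-butyldimethylsilyloxy)phenyl]ethynyl}-6-methylhepta-2,5-dien-1-ol | OC/C(C#Cc1cc(O[Si](C)(C)C(C)(C)C)ccc1O[Si](C)(C)C(C)(C)C)=C/CC=C(C)C
F7 | step 8 | (S)-1-[5-(3,6-dioxocyclohexa-1,4-dien-1-yl)furan-3-yl]-4-methylpent-3-en-1-yl 3-methylbut-2-enoate | CC(C)=CC[C@H](OC(=O)C=C(C)C)c1coc(C2=CC(=O)C=CC2=O)c1
A1 | direct plan | furan-3-carbaldehyde | O=Cc1ccoc1
A2 | direct plan | (±)-1-(furan-3-yl)-4-methylpent-3-en-1-ol | CC(C)=CCC(O)c1ccoc1
A3 | direct plan | (S)-1-(furan-3-yl)-4-methylpent-3-en-1-yl 3-methylbut-2-enoate | CC(C)=CC[C@H](OC(=O)C=C(C)C)c1ccoc1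
A4 | direct plan | 2-bromobenzene-1,4-diol (bromohydroquinone) | Oc1ccc(O)c(Br)c1
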